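**Strategy**

The route rests on cutting upper ring C at O1–C2 and C3–C4, which exposes an aryl ortho-quinone methide and an E-styrene. The feature exploited is the all-trans C2/C3/C4 triad of upper ring C, held between ring oxygen O1 and the diarylmethine C4 that is bonded to C8 of lower ring A. One inverse-demand (4+2) cycloaddition forms both bonds, closes ring C and sets the three stereocentres, with a C3 boronate as the masked hydroxyl. The precursor is a benzhydrol linking C8 of penta-O-benzyl-6-methylcatechin to a 4-benzyloxy-2-hydroxyphenyl ring, ionised by a chiral acid in the presence of an E-styrenylboronate.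

Key step: step 8

Assumption: the sense of facial induction of the chiral acid in step 8 towards the homochiral lower unit cannot be fixed on paper, so the catalyst meant is whichever antipode proves matched to the (4S) face.

**Route**

Step 1
Reactants: 1 (+)-catechin
Product: 2 5,7,3',4'-tetra-O-benzyl-(+)-catechin, (2R,3S)
Conditions: BnBr (4.2 equiv), K2CO3, DMF, 0 °C → rt
Reagents that add atoms: benzyl bromide, BrCc1ccccc1
Why: Williamson etherification in which carbonate ionises only the four phenols, so the C3 alcohol stays free and the mild base avoids the ring opening that would epimerise C2; both stereocentres come unchanged from 1.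

Step 2
Reactants: 2 5,7,3',4'-tetra-O-benzyl-(+)-catechin
Product: 3 3,5,7,3',4'-penta-O-benzyl-(+)-catechin, (2R,3S)
Conditions: NaH, BnBr, n-Bu4NI (cat.), THF, 0 °C → rt
Reagents that add atoms: benzyl bromide, BrCc1ccccc1
Why: Williamson etherification of the secondary alkoxide; with every phenol already capped there is no quinone methide path to C2 epimerisation, so (2R,3S) is kept.

Step 3
Reactants: 3 3,5,7,3',4'-penta-O-benzyl-(+)-catechin
Product: 4 8-bromo-3,5,7,3',4'-penta-O-benzylcatechin, (2R,3S)
Conditions: NBS (1.05 equiv), CH2Cl2, −78 °C → rt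
Reagents that add atoms: N-bromosuccinimide, O=C1CCC(=O)N1Br
Why: Electrophilic aromatic bromination of the phloroglucinol-type ring A, which in benzylated catechins takes one equivalent of NBS selectively at C8.

Step 4
Reactants: 4 8-bromo-3,5,7,3',4'-penta-O-benzylcatechin
Product: 5 8-bromo-6-iodo-3,5,7,3',4'-penta-O-benzylcatechin, (2R,3S)
Conditions: NIS (1.1 equiv), TFA (cat.), MeCN/CH2Cl2, 0 °C → rt
Reagents that add atoms: N-iodosuccinimide, O=C1CCC(=O)N1I
Why: Electrophilic aromatic iodination at C6, the last free position of ring A and the most electron-rich CH in the molecule (between two benzyloxy groups and para to O1).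

Step 5
Reactants: 5 8-bromo-6-iodo-3,5,7,3',4'-penta-O-benzylcatechin
Product: 6 8-bromo-6-methyl-3,5,7,3',4'-penta-O-benzylcatechin, (2R,3S)
Conditions: MeZnCl (1.5 equiv), Pd(PPh3)4 (5 mol %), THF, rt → 45 °C
Reagents that add atoms: methylzinc chloride, C[Zn]Cl
Why: Negishi cross-coupling in which zerovalent palladium inserts into the C–I bond much faster than into the C–Br bond, so the methyl group goes to C6 and the C8 bromide is kept as the handle for step 6.

Step 6
Reactants: 6 8-bromo-6-methyl-3,5,7,3',4'-penta-O-benzylcatechin; 7 4-benzyloxy-2-hydroxybenzaldehyde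
Product: 10 benzhydrol [(2R,3S)-3,5,7-tris(benzyloxy)-2-(3,4-dibenzyloxyphenyl)-6-methylchroman-8-yl](4-benzyloxy-2-hydroxyphenyl)methanol (both carbinol epimers), via aryllithium 8 (not isolated), via sodium phenoxide 9 (not isolated)
Conditions: 6, n-BuLi (1.05 equiv), THF, −78 °C; then 9 [from 7, NaH (1.0 equiv), THF, 0 °C], −78 → 0 °C; then H2O, pH 7 buffer wash
Reagents that add atoms: none
Why: Bromine–lithium exchange followed by 1,2-addition of the aryllithium to the aldehyde, whose phenol is turned into its sodium salt beforehand so that no aryllithium is spent as a base; the carbinol centre needs no control because step 8 planarises it.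

Step 7
Reactants: 11 3,4-dibenzyloxybenzaldehyde
Product: 12 (E)-2-[2-(3,4-dibenzyloxyphenyl)ethenyl]-4,4,5,5-tetramethyl-1,3,2-dioxaborolane
Conditions: CH2(Bpin)2 (1.2 equiv), lithium 2,2,6,6-tetramethylpiperidide (1.2 equiv), THF, 0 °C; then 11, −78 °C → rt
Reagents that add atoms: bis(pinacolato)borylmethane, CC1(C)OB(CB2OC(C)(C)C(C)(C)O2)OC1(C)C
Why: Boron–Wittig olefination, in which the α-boryl carbanion adds to the aldehyde and syn elimination of the boron oxide gives the E-alkenylboronate.

Step 8
Reactants: 10 benzhydrol (both carbinol epimers); 12 (E)-styrenylboronic acid pinacol ester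
Product: 14 octa-O-benzyl-3-deoxy-3-(pinacolatoboryl)fisetinidol-(4α→8)-6-methylcatechin (upper ring C all-trans; CIP labels 2S,3S,4S because boron ranks below carbon; lower unit 2R,3S), via E-ortho-quinone methide 13 (not isolated)
Conditions: 12 (3 equiv), 3,3'-bis(2,4,6-triisopropylphenyl)-1,1'-binaphthyl-2,2'-diyl N-triflylphosphoramide (10 mol %, its enantiomer chosen for (4S)-14), 4 Å MS, toluene, −30 → 0 °C, slow addition of 10
Reagents that add atoms: none
Why: The strong chiral acid ionises the doubly benzylic carbinol of 10 to the hydrogen-bonded E-ortho-quinone methide 13, whose methide carbon (C4) is attacked by the boron-bearing alkene carbon of 12 while the phenolic oxygen captures the benzylic carbon, where the 3,4-dibenzyloxyphenyl group stabilises the developing positive charge, in a concerted but asynchronous inverse-demand hetero-Diels–Alder reaction. The closest known reaction type is the chiral Brønsted acid-catalysed (4+2) cycloaddition of ortho-quinone methides, generated in the flask from 2-hydroxybenzhydrols, with styrenes including E-β-substituted ones, an acid of this strength being the usual choice when the alkene offers no hydrogen-bond donor. Upper ring C closes by this intermolecular (4+2) cycloaddition, in which O1–C2 and C3–C4 are formed across the four-atom O=C8a–C4a=C4 unit. C2 and C3 are set relative to each other by suprafacial transfer of the E-alkene geometry (2,3-trans), C4 relative to C2 by the E geometry of 13, which is open because C5 of the upper unit bears only hydrogen, together with the endo position of the dienophile aryl group (2,4-cis, hence 3,4-trans), and the absolute sense at C4 relative to the homochiral lower unit by the chiral counter-anion held at the quinone methide oxygen. The step needs regioselectivity, secured by the cation-stabilising aryl group on the alkene carbon that bonds to oxygen, and chemoselectivity for ring closure over loss of boron or arylation by a second molecule of 10, secured by the weakly Lewis acidic pinacol ester, the base-free cold medium, slow addition of 10 to excess 12, and the C6 methyl group that blocks the last free position of lower ring A.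

Step 9
Reactants: 14 octa-O-benzyl C3 pinacol boronate
Product: 15 octa-O-benzyl-fisetinidol-(4α→8)-6-methylcatechin (upper unit 2R,3S,4S; lower unit 2R,3S)
Conditions: NaBO3·4H2O (5 equiv), THF/H2O (1:1), rt
Reagents that add atoms: sodium perborate (NaBO3·4H2O, dimeric peroxoborate), [Na+].[Na+].O[B-]1(O)OO[B-](O)(O)OO1
Why: Oxidation of the secondary boronate by 1,2-migration of C3 from boron to the peroxide oxygen with retention, so the hydroxyl arrives trans to both neighbours; the mild perborate is chosen to disfavour β-elimination of the ring oxygen, and no free phenol is present to be oxidised.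

Step 10
Reactants: 15 octa-O-benzyl-fisetinidol-(4α→8)-6-methylcatechin
Product: 16 fisetinidol-(4α→8)-6-methylcatechin, CNP0288113.1 (upper unit 2R,3S,4S; lower unit 2R,3S)
Conditions: H2 (1 atm), Pd(OH)2/C, THF/MeOH, rt
Reagents that add atoms: none
Why: Catalytic hydrogenolysis of the eight benzyl ethers under conditions that are standard for benzylated flavan dimers and leave the C2–O1 and C4–C8 benzylic bonds and all five stereocentres untouched.

**Compound list**

1 | (+)-catechin, (2R,3S) | Oc1cc(O)c2c(c1)O[C@H](c1ccc(O)c(O)c1)[C@@H](O)C2 | starting material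
2 | 5,7,3',4'-tetra-O-benzyl-(+)-catechin, (2R,3S) | c1ccccc1COc1cc(OCc3ccccc3)c2c(c1)O[C@H](c1ccc(OCc3ccccc3)c(OCc3ccccc3)c1)[C@@H](O)C2 | intermediate
3 | 3,5,7,3',4'-penta-O-benzyl-(+)-catechin, (2R,3S) | c1ccccc1COc1cc(OCc3ccccc3)c2c(c1)O[C@H](c1ccc(OCc3ccccc3)c(OCc3ccccc3)c1)[C@@H](OCc1ccccc1)C2 | intermediate
4 | 8-bromo-3,5,7,3',4'-penta-O-benzylcatechin, (2R,3S) | Brc1c(OCc3ccccc3)cc(OCc3ccccc3)c2c1O[C@H](c1ccc(OCc3ccccc3)c(OCc3ccccc3)c1)[C@@H](OCc1ccccc1)C2 | intermediate
5 | 8-bromo-6-iodo-3,5,7,3',4'-penta-O-benzylcatechin, (2R,3S) | Brc1c(OCc3ccccc3)c(I)c(OCc3ccccc3)c2c1O[C@H](c1ccc(OCc3ccccc3)c(OCc3ccccc3)c1)[C@@H](OCc1ccccc1)C2 | intermediate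
6 | 8-bromo-6-methyl-3,5,7,3',4'-penta-O-benzylcatechin, (2R,3S) | Brc1c(OCc3ccccc3)c(C)c(OCc3ccccc3)c2c1O[C@H](c1ccc(OCc3ccccc3)c(OCc3ccccc3)c1)[C@@H](OCc1ccccc1)C2 | intermediate
7 | 4-benzyloxy-2-hydroxybenzaldehyde | O=Cc1ccc(OCc2ccccc2)cc1O | starting material
8 | 8-lithio-6-methyl-3,5,7,3',4'-penta-O-benzylcatechin, (2R,3S), aryllithium formed in the flask | [Li]c1c(OCc3ccccc3)c(C)c(OCc3ccccc3)c2c1O[C@H](c1ccc(OCc3ccccc3)c(OCc3ccccc3)c1)[C@@H](OCc1ccccc1)C2 | intermediate
9 | sodium 5-benzyloxy-2-formylphenoxide, formed in the flask | O=Cc1ccc(OCc2ccccc2)cc1[O-].[Na+] | intermediate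
10 | benzhydrol [(2R,3S)-3,5,7-tris(benzyloxy)-2-(3,4-dibenzyloxyphenyl)-6-methylchroman-8-yl](4-benzyloxy-2-hydroxyphenyl)methanol, both carbinol epimers | Cc1c(OCc6ccccc6)c2c(c(C(O)c3ccc(OCc4ccccc4)cc3O)c1OCc1ccccc1)O[C@H](c1ccc(OCc3ccccc3)c(OCc3ccccc3)c1)[C@@H](OCc1ccccc1)C2 | intermediate
11 | 3,4-dibenzyloxybenzaldehyde | O=Cc1ccc(OCc2ccccc2)c(OCc2ccccc2)c1 | starting material
12 | (E)-2-[2-(3,4-dibenzyloxyphenyl)ethenyl]-4,4,5,5-tetramethyl-1,3,2-dioxaborolane | CC1(C)OB(/C=C/c2ccc(OCc3ccccc3)c(OCc3ccccc3)c2)OC1(C)C | intermediate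
13 | E-ortho-quinone methide, (E)-3-benzyloxy-6-[(lower-unit C8-aryl)methylidene]cyclohexa-2,4-dien-1-one, lower unit (2R,3S), formed in the flask | O=C1C=C(OCc2ccccc2)C=C/C1=C\c1c(OCc3ccccc3)c(C)c(OCc3ccccc3)c2c1O[C@H](c1ccc(OCc3ccccc3)c(OCc3ccccc3)c1)[C@@H](OCc1ccccc1)C2 | intermediate
14 | octa-O-benzyl-3-deoxy-3-(pinacolatoboryl)fisetinidol-(4α→8)-6-methylcatechin, upper ring C all-trans (CIP 2S,3S,4S), lower unit (2R,3S) | Cc1c(OCc6ccccc6)c2c(c([C@@H]3c4ccc(OCc5ccccc5)cc4O[C@H](c4ccc(OCc5ccccc5)c(OCc5ccccc5)c4)[C@H]3B3OC(C)(C)C(C)(C)O3)c1OCc1ccccc1)O[C@H](c1ccc(OCc3ccccc3)c(OCc3ccccc3)c1)[C@@H](OCc1ccccc1)C2 | intermediate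
15 | octa-O-benzyl-fisetinidol-(4α→8)-6-methylcatechin, upper unit (2R,3S,4S), lower unit (2R,3S) | Cc1c(OCc6ccccc6)c2c(c([C@@H]3c4ccc(OCc5ccccc5)cc4O[C@H](c4ccc(OCc5ccccc5)c(OCc5ccccc5)c4)[C@H]3O)c1OCc1ccccc1)O[C@H](c1ccc(OCc3ccccc3)c(OCc3ccccc3)c1)[C@@H](OCc1ccccc1)C2 | intermediate
16 | fisetinidol-(4α→8)-6-methylcatechin, CNP0288113.1, upper unit (2R,3S,4S), lower unit (2R,3S) | Cc1c(O)c2c(c([C@@H]3c4ccc(O)cc4O[C@H](c4ccc(O)c(O)c4)[C@H]3O)c1O)O[C@H](c1ccc(O)c(O)c1)[C@@H](O)C2 | target

**Step count and risks**

Total step count: 10. Longest linear sequence: 9 steps (steps 1–6 and 8–10); step 7 is a one-step branch.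

Steps most likely to fail:

1. Step 8. The benzylic cation that develops β to boron may lose the boryl group before O1–C2 closes, which gives alkenyl transfer and no ring. The quinone methide may also be arylated by ring A of a second molecule of 10, and the catalyst may fail to override the facial bias of the twisted lower ring. The fallback sets out from 10, with the alkyne drawn from 11, and returns at 15. Aldehyde 11 is homologated with dimethyl (1-diazo-2-oxopropyl)phosphonate and K2CO3 in MeOH (Ohira–Bestmann variant of the Seyferth–Gilbert reaction) to 3,4-dibenzyloxyphenylacetylene F1. Under the same acid catalysis, with the catalyst enantiomer chosen for the (4S) product, the quinone methide from 10 adds F1 in a (4+2) sense to give the 2-aryl-4H-chromene (flav-2-ene) F2. The cycloaddition then has to set C4 only, and an unwanted C4 epimer, being a diastereomer, can be removed by chromatography. Hydroboration of the enol ether double bond with BH3·SMe2 places boron at C3 on the face away from the C4 aryl group and hydrogen at C2 on the same face, giving the all-trans C3 borane F3. Oxidation with NaBO3·4H2O comes back to the route at 15.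

2. Step 6. Addition of the hindered aryllithium to the electron-rich phenoxide aldehyde may be slow, so that proton transfer or attack on a benzylic ether takes over, and the acid-labile product may ionise during isolation. The fallback sets out from 7 and returns at 10. Aldehyde 7 is silylated (TBSCl, imidazole, CH2Cl2) to 4-benzyloxy-2-(tert-butyldimethylsilyloxy)benzaldehyde F4, a neutral and fully electrophilic aldehyde. Aryllithium 8, made from 6 as in step 6, is added at −78 °C to give the silyl-protected benzhydrol F5. Desilylation with TBAF buffered with AcOH in THF at 0 °C gives 10.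

3. Step 5. Insertion of palladium into the hindered C6–I bond may be slow enough for competing insertion at C8–Br or hydrodehalogenation to erode the chemoselectivity. The fallback sets out from 5 and returns at 6. Iodine–lithium exchange with one equivalent of n-BuLi in THF at −100 °C, which is much faster than bromine–lithium exchange, gives the 8-bromo-6-lithio species F6, and a MeI quench at that temperature gives 6.

**Further compounds**

F1 | step 8 | 3,4-dibenzyloxyphenylacetylene | C#Cc1ccc(OCc2ccccc2)c(OCc2ccccc2)c1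
F2 | step 8 | octa-O-benzyl 2-aryl-4H-chromene (flav-2-ene) joined through C4 to C8 of 6-methylcatechin, (4S), lower unit (2R,3S) | Cc1c(OCc6ccccc6)c2c(c([C@@H]3c4ccc(OCc5ccccc5)cc4OC(c4ccc(OCc5ccccc5)c(OCc5ccccc5)c4)=C3)c1OCc1ccccc1)O[C@H](c1ccc(OCc3ccccc3)c(OCc3ccccc3)c1)[C@@H](OCc1ccccc1)C2
F3 | step 8 | octa-O-benzyl dimer with a BH2 group at C3 of the upper unit, upper ring C all-trans, lower unit (2R,3S) | Cc1c(OCc6ccccc6)c2c(c([C@@H]3c4ccc(OCc5ccccc5)cc4O[C@H](c4ccc(OCc5ccccc5)c(OCc5ccccc5)c4)[C@H]3B)c1OCc1ccccc1)O[C@H](c1ccc(OCc3ccccc3)c(OCc3ccccc3)c1)[C@@H](OCc1ccccc1)C2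
F4 | step 6 | 4-benzyloxy-2-(tert-butyldimethylsilyloxy)benzaldehyde | O=Cc1ccc(OCc2ccccc2)cc1O[Si](C)(C)C(C)(C)C
F5 | step 6 | benzhydrol 10 with its phenol as the tert-butyldimethylsilyl ether, both carbinol epimers, lower unit (2R,3S) | Cc1c(OCc6ccccc6)c2c(c(C(O)c3ccc(OCc4ccccc4)cc3O[Si](C)(C)C(C)(C)C)c1OCc1ccccc1)O[C@H](c1ccc(OCc3ccccc3)c(OCc3ccccc3)c1)[C@@H](OCc1ccccc1)C2
F6 | step 5 | 8-bromo-6-lithio-3,5,7,3',4'-penta-O-benzylcatechin, (2R,3S) | Brc1c(OCc3ccccc3)c([Li])c(OCc3ccccc3)c2c1O[C@H](c1ccc(OCc3ccccc3)c(OCc3ccccc3)c1)[C@@H](OCc1ccccc1)C2
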